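**Retrosynthetic overview**

1. The target is a 3,3''-linked biflavanone of configuration (2S,3R,2''S,3''R), both pyranone rings 2,3-trans: a liquiritigenin half (rings A, C, B, unprimed atoms) and a naringenin half (rings A'', C'', B'', double-primed atoms). The last step is global debenzylation.
2. Key disconnection: pyranone ring C'' is opened at O-1''–C-8a'' and at C-2''–C-3'', giving the 1,4-diketone 12 (protected liquiritigenin with a CH2–CO–(2-fluoroaryl) chain on C-3) and 4-(benzyloxy)benzaldehyde. Forward, this is an aldol addition, an SNAr ring closure and a C-3'' epimerisation in one flask.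
3. Enabling feature: the C-4'' aryl ketone. Its α-carbon C-3'' is the only enolisable methylene, and through C-4a'' it activates the ortho carbon C-8a'' of ring A'' (fluorine-bearing in the precursor) for attack by the aldolate oxygen.
4. Diketone 12 comes from C-3 alkylation of the (2S)-flavanone 4 with bromoketone 10 (C-3–C-3'' bond, C-3 set trans). Flavanone 4 comes from an asymmetric conjugate addition of an arylboronic acid to a chromone, which sets C-2, the only stereocentre made by catalysis.
5. Ring order: rings A and C are bought as a chromone and ring B is attached at C-2; ring A'' is bought as a fluororesorcinol; ring C'' is closed last, in the key step, which also brings in ring B''.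

Key step: step 7

Assumption: the Pd/pyridine–oxazoline catalyst is taken to add the aryl group to the chromone with the same facial sense as to 3-substituted cyclohexenones, so that the (R)-ligand gives the (2S)-flavanone; should the sense be opposite, the (S)-ligand is used.

**Route**

Step 1
Reactants: 1 7-hydroxy-4H-chromen-4-one
Product: 2 7-(benzyloxy)-4H-chromen-4-one
Conditions: BnBr, K2CO3, acetone, reflux
Reagents that add atoms: benzyl bromide, BrCc1ccccc1
Why: Williamson ether synthesis, in which the 7-hydroxyl is the only acidic site and its phenoxide is benzylated by SN2 while the chromone ring is inert to carbonate in acetone.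

Step 2
Reactants: 2 7-(benzyloxy)-4H-chromen-4-one; 3 [4-(benzyloxy)phenyl]boronic acid
Product: 4 (2S)-7-(benzyloxy)-2-[4-(benzyloxy)phenyl]-2,3-dihydro-4H-chromen-4-one
Conditions: Pd(OCOCF3)2 (5 mol %), (R)-4-tert-butyl-2-(pyridin-2-yl)-4,5-dihydrooxazole (6 mol %), NH4PF6 (30 mol %), H2O (5 equiv), ClCH2CH2Cl, 60 °C
Reagents that add atoms: none
Why: Palladium-catalysed asymmetric conjugate addition of an arylboronic acid to a chromone, a known entry to enantioenriched flavanones, in which an arylpalladium species of divalent palladium carrying the pyridine–oxazoline ligand inserts C2=C3 on one enantioface and the palladium enolate is protonated by water, so that the ligand sets C-2 as S and the non-basic medium keeps the flavanone from ring opening and racemisation.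

Step 3
Reactants: 5 5-fluorobenzene-1,3-diol
Product: 7 1-(2-fluoro-4,6-dihydroxyphenyl)ethan-1-one, via ketiminium chloride 6 (not isolated)
Conditions: MeCN, ZnCl2, HCl (g), Et2O, 0 °C; then H2O, 100 °C
Reagents that add atoms: acetonitrile, CC#N; water, O
Why: Houben–Hoesch acylation, in which the nitrilium electrophile attacks the resorcinol position para to one hydroxyl and ortho to the other (next to fluorine), as resorcinol and 5-substituted resorcinols are known to do, and hydrolysis of the ketiminium salt 6 gives the ortho-fluoro aryl methyl ketone.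

Step 4
Reactants: 7 1-(2-fluoro-4,6-dihydroxyphenyl)ethan-1-one
Product: 8 1-[2,4-bis(benzyloxy)-6-fluorophenyl]ethan-1-one
Conditions: BnBr (2.3 equiv), K2CO3, DMF, 60 °C
Reagents that add atoms: benzyl bromide, BrCc1ccccc1
Why: Williamson ether synthesis of both phenols, the hydrogen-bonded ortho one needing DMF and warming, while the aryl fluoride is not displaced by carbonate or phenoxide at this temperature.

Step 5
Reactants: 8 1-[2,4-bis(benzyloxy)-6-fluorophenyl]ethan-1-one
Product: 10 1-[2,4-bis(benzyloxy)-6-fluorophenyl]-2-bromoethan-1-one, via silyl enol ether 9 (not isolated)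
Conditions: Me3SiOSO2CF3, Et3N, CH2Cl2, 0 °C; then NBS, −78 to 0 °C
Reagents that add atoms: N-bromosuccinimide, O=C1CCC(=O)N1Br
Why: Soft enolisation to the silyl enol ether 9 followed by electrophilic bromination with NBS places bromine only on the α-carbon and avoids the ring bromination that Br2 would risk on this electron-rich arene.

Step 6
Reactants: 4 (2S)-7-(benzyloxy)-2-[4-(benzyloxy)phenyl]-2,3-dihydro-4H-chromen-4-one; 10 1-[2,4-bis(benzyloxy)-6-fluorophenyl]-2-bromoethan-1-one
Product: 12 (2S,3R)-7-(benzyloxy)-2-[4-(benzyloxy)phenyl]-3-{2-[2,4-bis(benzyloxy)-6-fluorophenyl]-2-oxoethyl}-2,3-dihydro-4H-chromen-4-one, via lithium enolate 11 (not isolated)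
Conditions: LiN(SiMe3)2 (1.05 equiv), THF, −78 °C; then 10, DMPU, −78 to −40 °C; AcOH, −40 °C
Reagents that add atoms: none
Why: Alkylation of a ketone lithium enolate with an α-bromo ketone (SN2) to a 1,4-diketone, in which the ring C-2–O-1 bond of enolate 11 lies close to the nodal plane of the enolate so that ring opening by β-elimination (which would racemise C-2) should be slow at −78 °C, the 2,6-disubstituted aryl group shields the carbonyl of 10 so that attack goes to CH2Br, and the electrophile approaches C-3 anti to the C-2 aryl group to give the 2,3-trans (3R) product, which is also the thermodynamically preferred epimer.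

Step 7
Reactants: 12 (2S,3R)-7-(benzyloxy)-2-[4-(benzyloxy)phenyl]-3-{2-[2,4-bis(benzyloxy)-6-fluorophenyl]-2-oxoethyl}-2,3-dihydro-4H-chromen-4-one; 13 4-(benzyloxy)benzaldehyde
Product: 17 (2S,3R)-7-(benzyloxy)-2-[4-(benzyloxy)phenyl]-3-{(2S,3R)-5,7-bis(benzyloxy)-2-[4-(benzyloxy)phenyl]-4-oxo-3,4-dihydro-2H-chromen-3-yl}-2,3-dihydro-4H-chromen-4-one, via lithium Z-enolate 14 (not isolated), via lithium syn-aldolate 15 (not isolated), via cis biflavanone epimer 16 (not isolated)
Conditions: LiN(SiMe3)2 (1.05 equiv), THF, −78 °C; 13 (1.05 equiv), −78 °C; then DMPU, −78 to 0 °C; then DBU (0.2 equiv), 0 °C to rt; aq NH4Cl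
Reagents that add atoms: none
Why: Proposed new method: LiN(SiMe3)2 removes a proton from the only methylene of 12 (C-3'') to give the Z lithium enolate 14, which adds to aldehyde 13 through a closed six-membered chair (Zimmerman–Traxler) transition state to form C-3''–C-2'' as the syn aldolate 15; on warming with DMPU the aldolate oxygen attacks C-8a'', ortho to the C-4'' carbonyl, and expels fluoride through a carbonyl-stabilised Meisenheimer adduct (O-1''–C-8a''), and catalytic DBU then epimerises C-3'' of the cis flavanone 16 to give 17. The closest known reactions are the lithium enolate aldol addition of alkyl aryl ketones and the base-mediated SNAr ring closure of 3-hydroxy-1-(2-fluoroaryl)propan-1-ones to chroman-4-ones; their union in one flask on a 1,4-diketone that carries a second, enolisable flavanone is the new element. The single ring closed, pyranone ring C'', is formed by a six-membered intramolecular addition–elimination at the sp2 carbon C-8a'' (the C–F bond exocyclic to the new ring), not by the usual oxa-Michael closure at C-2''. C-2'' is set under kinetic control by relay from C-3: in the enolate conformer that has H-3 eclipsed with the enolate double bond (allylic 1,3-strain) the C-2 carbon and its equatorial aryl group cover one face, the aldehyde should therefore add from the face of the flat C-4 carbonyl, and the Z enolate geometry then fixes the (2''S,3''S) syn adduct; C-3'' is finally set under thermodynamic control, the 2'',3''-trans diequatorial epimer (3''R) being favoured, while C-2 and C-3 are not touched. The step needs site-selective enolisation (the C-3'' methylene rather than the tertiary C-3 methine, whose enolate could open ring C and endanger C-2), ring closure faster than retro-aldol, and no reaction of a second aldehyde; the substrate secures these through a single unhindered CH2 next to a ketone that cannot enolise on its other side and through the fluoride placed ortho to that same ketone, so that the lithium-chelated aldolate oxygen is held beside C-8a'', and the stoichiometry (one equivalent each of base and aldehyde) does the rest.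

Step 8
Reactants: 17 (2S,3R)-7-(benzyloxy)-2-[4-(benzyloxy)phenyl]-3-{(2S,3R)-5,7-bis(benzyloxy)-2-[4-(benzyloxy)phenyl]-4-oxo-3,4-dihydro-2H-chromen-3-yl}-2,3-dihydro-4H-chromen-4-one
Product: 18 (2S,3R)-3-[(2S,3R)-5,7-dihydroxy-2-(4-hydroxyphenyl)-4-oxo-3,4-dihydro-2H-chromen-3-yl]-7-hydroxy-2-(4-hydroxyphenyl)-2,3-dihydro-4H-chromen-4-one
Conditions: H2 (1 atm), Pd/C (10 wt %), EtOAc/MeOH, rt
Reagents that add atoms: none
Why: Catalytic hydrogenolysis of the five benzyl aryl ethers under neutral conditions, which does not enolise the two ketones and so leaves all four stereocentres untouched, the primary benzyl ethers being expected to cleave faster than the secondary benzylic C-2–O-1 and C-2''–O-1'' ring bonds so that the reaction is stopped at full debenzylation.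

**Compound list**

1 | 7-hydroxy-4H-chromen-4-one | O=c1ccoc2cc(O)ccc12 | starting material
2 | 7-(benzyloxy)-4H-chromen-4-one | O=c1ccoc2cc(OCc3ccccc3)ccc12 | intermediate
3 | [4-(benzyloxy)phenyl]boronic acid | OB(O)c1ccc(OCc2ccccc2)cc1 | starting material
4 | (2S)-7-(benzyloxy)-2-[4-(benzyloxy)phenyl]-2,3-dihydro-4H-chromen-4-one | O=C1c2ccc(OCc3ccccc3)cc2O[C@H](c2ccc(OCc3ccccc3)cc2)C1 | intermediate
5 | 5-fluorobenzene-1,3-diol | Oc1cc(O)cc(F)c1 | starting material
6 | 1-(2-fluoro-4,6-dihydroxyphenyl)ethan-1-iminium chloride | CC(=[NH2+])c1c(O)cc(O)cc1F.[Cl-] | intermediate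
7 | 1-(2-fluoro-4,6-dihydroxyphenyl)ethan-1-one | CC(=O)c1c(O)cc(O)cc1F | intermediate
8 | 1-[2,4-bis(benzyloxy)-6-fluorophenyl]ethan-1-one | CC(=O)c1c(OCc2ccccc2)cc(OCc2ccccc2)cc1F | intermediate
9 | ({1-[2,4-bis(benzyloxy)-6-fluorophenyl]ethenyl}oxy)trimethylsilane | C=C(O[Si](C)(C)C)c1c(OCc2ccccc2)cc(OCc2ccccc2)cc1F | intermediate
10 | 1-[2,4-bis(benzyloxy)-6-fluorophenyl]-2-bromoethan-1-one | O=C(CBr)c1c(OCc2ccccc2)cc(OCc2ccccc2)cc1F | intermediate
11 | lithium (2S)-7-(benzyloxy)-2-[4-(benzyloxy)phenyl]-2H-chromen-4-olate | [Li]OC1=C[C@@H](c2ccc(OCc3ccccc3)cc2)Oc2cc(OCc3ccccc3)ccc12 | intermediate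
12 | (2S,3R)-7-(benzyloxy)-2-[4-(benzyloxy)phenyl]-3-{2-[2,4-bis(benzyloxy)-6-fluorophenyl]-2-oxoethyl}-2,3-dihydro-4H-chromen-4-one | O=C1c2ccc(OCc3ccccc3)cc2O[C@H](c2ccc(OCc3ccccc3)cc2)[C@H]1CC(=O)c1c(OCc2ccccc2)cc(OCc2ccccc2)cc1F | intermediate
13 | 4-(benzyloxy)benzaldehyde | O=Cc1ccc(OCc2ccccc2)cc1 | starting material
14 | lithium (Z)-enolate of 12 formed at C-3'' (O–Li cis to the flavanon-3-yl group) | O=C1c2ccc(OCc3ccccc3)cc2O[C@H](c2ccc(OCc3ccccc3)cc2)[C@H]1/C=C(\O[Li])c1c(OCc2ccccc2)cc(OCc2ccccc2)cc1F | intermediate
15 | lithium (2''S,3''S)-syn-aldolate: lithium (1S,2S)-3-[2,4-bis(benzyloxy)-6-fluorophenyl]-1-[4-(benzyloxy)phenyl]-2-{(2S,3R)-7-(benzyloxy)-2-[4-(benzyloxy)phenyl]-4-oxo-3,4-dihydro-2H-chromen-3-yl}-3-oxopropan-1-olate | O=C1c2ccc(OCc3ccccc3)cc2O[C@H](c2ccc(OCc3ccccc3)cc2)[C@H]1[C@H](C(=O)c1c(OCc2ccccc2)cc(OCc2ccccc2)cc1F)[C@H](O[Li])c1ccc(OCc2ccccc2)cc1 | intermediate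
16 | (2S,3R)-7-(benzyloxy)-2-[4-(benzyloxy)phenyl]-3-{(2S,3S)-5,7-bis(benzyloxy)-2-[4-(benzyloxy)phenyl]-4-oxo-3,4-dihydro-2H-chromen-3-yl}-2,3-dihydro-4H-chromen-4-one (2'',3''-cis) | O=C1c2ccc(OCc3ccccc3)cc2O[C@H](c2ccc(OCc3ccccc3)cc2)[C@H]1[C@@H]1C(=O)c2c(OCc3ccccc3)cc(OCc3ccccc3)cc2O[C@@H]1c1ccc(OCc2ccccc2)cc1 | intermediate
17 | (2S,3R)-7-(benzyloxy)-2-[4-(benzyloxy)phenyl]-3-{(2S,3R)-5,7-bis(benzyloxy)-2-[4-(benzyloxy)phenyl]-4-oxo-3,4-dihydro-2H-chromen-3-yl}-2,3-dihydro-4H-chromen-4-one | O=C1c2ccc(OCc3ccccc3)cc2O[C@H](c2ccc(OCc3ccccc3)cc2)[C@H]1[C@H]1C(=O)c2c(OCc3ccccc3)cc(OCc3ccccc3)cc2O[C@@H]1c1ccc(OCc2ccccc2)cc1 | intermediate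
18 | (2S,3R)-3-[(2S,3R)-5,7-dihydroxy-2-(4-hydroxyphenyl)-4-oxo-3,4-dihydro-2H-chromen-3-yl]-7-hydroxy-2-(4-hydroxyphenyl)-2,3-dihydro-4H-chromen-4-one | O=C1c2ccc(O)cc2O[C@H](c2ccc(O)cc2)[C@H]1[C@H]1C(=O)c2c(O)cc(O)cc2O[C@@H]1c1ccc(O)cc1 | target

**Step count and risks**

Total step count: 8. Longest linear sequence: 6 steps (steps 3, 4, 5, 6, 7 and 8, from 5-fluorobenzene-1,3-diol); the flavanone branch (steps 1 and 2) joins at step 6.

Steps most likely to fail:

Step 7 (Proposed new method). The lithium aldolate may revert by retro-aldol before the slower SNAr closure, so that the kinetic facial selectivity at C-2'' is lost. Competing deprotonation at C-3 could also open ring C and erode C-2. The fallback sets out from 12 and separates the two events, using known chemistry. A boron-mediated aldol addition to 13 (n-Bu2BOSO2CF3, i-Pr2NEt, CH2Cl2, −78 °C; H2O2, pH 7 buffer work-up) would give the isolated syn adduct (2S,3R)-7-(benzyloxy)-2-[4-(benzyloxy)phenyl]-3-{(2S,3S)-1-[2,4-bis(benzyloxy)-6-fluorophenyl]-3-[4-(benzyloxy)phenyl]-3-hydroxy-1-oxopropan-2-yl}-2,3-dihydro-4H-chromen-4-one F1. Boron aldolates do not revert, and the diastereomers can be separated at this stage. If the substrate bias proves low, a diisopinocampheylboron triflate of the matching sense would replace the dibutylboron reagent. Ring closure of F1 by intramolecular SNAr (Cs2CO3, DMF, rt) would give 16, and brief DBU treatment returns to the route at 17.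

Step 6. Proton transfer from the acidic bromoketone 10 or from product 12 to enolate 11 may stall the alkylation or cause double alkylation. Base-induced opening of ring C would erode the configuration at C-2. The fallback sets out from 4 and avoids the basic enolate. Soft enolisation (Me3SiOSO2CF3, Et3N, CH2Cl2, 0 °C) would give {[(2S)-7-(benzyloxy)-2-[4-(benzyloxy)phenyl]-2H-chromen-4-yl]oxy}trimethylsilane F2. Visible-light photoredox coupling of F2 with 10 (Ru(bpy)3Cl2, 2,6-lutidine, MeCN, blue LED, rt) would then proceed by addition of the α-keto radical to C-3 anti to the C-2 aryl group, followed by oxidation and loss of the silyl group. Any cis epimer would be equilibrated with Et3N. The route is rejoined at 12.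

Step 8. Over-reduction may occur: hydrogenolytic cleavage of the benzylic C-2–O-1 and C-2''–O-1'' ring bonds, or reduction of the aryl ketones, could compete with the last debenzylations. The fallback sets out from 17 and uses Lewis-acid dealkylation instead of hydrogenolysis: BCl3 with pentamethylbenzene as benzyl cation scavenger, CH2Cl2, −78 °C. It arrives directly at 18 and makes no new compound (entry F0).

**Further compounds**

F1 | step 7 | (2S,3R)-7-(benzyloxy)-2-[4-(benzyloxy)phenyl]-3-{(2S,3S)-1-[2,4-bis(benzyloxy)-6-fluorophenyl]-3-[4-(benzyloxy)phenyl]-3-hydroxy-1-oxopropan-2-yl}-2,3-dihydro-4H-chromen-4-one | O=C1c2ccc(OCc3ccccc3)cc2O[C@H](c2ccc(OCc3ccccc3)cc2)[C@H]1[C@H](C(=O)c1c(OCc2ccccc2)cc(OCc2ccccc2)cc1F)[C@H](O)c1ccc(OCc2ccccc2)cc1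
F2 | step 6 | {[(2S)-7-(benzyloxy)-2-[4-(benzyloxy)phenyl]-2H-chromen-4-yl]oxy}trimethylsilane | C[Si](C)(C)OC1=C[C@@H](c2ccc(OCc3ccccc3)cc2)Oc2cc(OCc3ccccc3)ccc12
F0 | step 8 | none | none
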